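**Strategy**

The route rests on cutting the unbranched decamethylene tether between its third and fourth carbon counted from C6 of the 2‑pyranone ring, a CH2–CH2 bond remote from both the heterocycle and the sulfur. Both carbons begin as α‑carbons of carboxylic acids. 4‑(3,4‑Dimethoxy‑5‑methyl‑2‑oxo‑2H‑pyran‑6‑yl)butanoic acid and 8‑(methylsulfanyl)octanoic acid are activated in situ as N‑hydroxyphthalimide esters and united by a nickel‑electrocatalytic doubly decarboxylative C(sp3)–C(sp3) coupling, a reductive like‑polarity union that expels two CO2. The feature exploited is that ring carbon C6, tether carbons C1'–C3' and the lost carboxyl carbon together form a glutarate unit, so the pyranone acid follows from a β‑keto ester dianion acylation and enol lactonisation.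

Key step: step 7

Remark on the chemistry: the target has no stereocentre and no stereogenic double bond, so it is achiral and is reached as drawn without stereocontrol. Enolates and other metalated forms of numbered compounds are treated as forms of those compounds and are not numbered separately.

**Route**

Step 1
Reactants: 1 methyl 2‑methoxyacetate; 2 propanoyl chloride
Product: 3 methyl 2‑methoxy‑3‑oxopentanoate (racemic, enolisable)
Conditions: 1 (2.1 equiv), LDA (2.1 equiv), THF, −78 °C; then 2 (1.0 equiv), −78 °C; aq. NH4Cl
Reagents that add atoms: none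
Why: Crossed Claisen C‑acylation of a preformed lithium ester enolate by an acid chloride, in which the second equivalent of enolate converts the more acidic β‑keto ester into its enolate and so prevents over‑acylation.

Step 2
Reactants: 3 methyl 2‑methoxy‑3‑oxopentanoate; 4 5‑(tert‑butoxy)‑5‑oxopentanoic acid (mono‑tert‑butyl glutarate)
Product: 6 9‑tert‑butyl 1‑methyl 2‑methoxy‑4‑methyl‑3,5‑dioxononanedioate (mixture of diastereomers and enol tautomers), via acyl imidazole 5 (not isolated)
Conditions: 4, CDI (1.05 equiv), THF, rt; separately 3 (3.0 equiv), LDA (6.1 equiv), THF, −78 → 0 °C; then the solution of 5, −78 → −20 °C; aq. HCl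
Reagents that add atoms: 1,1'‑carbonyldiimidazole O=C(n1ccnc1)n1ccnc1 (supplies the imidazole unit of intermediate 5 only)
Why: Claisen‑type γ‑acylation of a β‑keto ester dianion by an acyl imidazole made in situ, in which the more basic γ‑carbanion reacts, excess dianion absorbs the acidic protons of free imidazole and of the diketo ester, and the hindered tert‑butyl ester does not compete as an electrophile.

Step 3
Reactants: 6 9‑tert‑butyl 1‑methyl 2‑methoxy‑4‑methyl‑3,5‑dioxononanedioate
Product: 7 tert‑butyl 4‑(4‑hydroxy‑3‑methoxy‑5‑methyl‑2‑oxo‑2H‑pyran‑6‑yl)butanoate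
Conditions: DBU (2 equiv), toluene, 60 °C; aq. HCl
Reagents that add atoms: none
Why: Base‑mediated enol lactonisation (6‑exo‑trig acyl substitution) of a 3,5‑diketo ester, in which the enol oxygen of the C5 ketone displaces methoxide from the C1 methyl ester to give the 4‑hydroxy‑2‑pyranone and removes both labile stereocentres, the tert‑butyl ester being inert to DBU.

Step 4
Reactants: 7 tert‑butyl 4‑(4‑hydroxy‑3‑methoxy‑5‑methyl‑2‑oxo‑2H‑pyran‑6‑yl)butanoate
Product: 8 tert‑butyl 4‑(3,4‑dimethoxy‑5‑methyl‑2‑oxo‑2H‑pyran‑6‑yl)butanoate
Conditions: Me2SO4 (1.5 equiv), K2CO3 (2.5 equiv), acetone, reflux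
Reagents that add atoms: dimethyl sulfate COS(=O)(=O)OC
Why: Williamson‑type O‑methylation of the acidic vinylogous acid, for which dimethyl sulfate with K2CO3 in acetone should favour attack through O‑4 and so retain the 2‑pyranone, while the tert‑butyl ester is untouched.

Step 5
Reactants: 8 tert‑butyl 4‑(3,4‑dimethoxy‑5‑methyl‑2‑oxo‑2H‑pyran‑6‑yl)butanoate
Product: 9 4‑(3,4‑dimethoxy‑5‑methyl‑2‑oxo‑2H‑pyran‑6‑yl)butanoic acid
Conditions: TFA/CH2Cl2 (1:3), rt
Reagents that add atoms: none
Why: Acidolysis of a tert‑butyl ester with loss of isobutene, under which the methoxy groups and the pyranone lactone should be stable.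

Step 6
Reactants: 10 8‑bromooctanoic acid
Product: 11 8‑(methylsulfanyl)octanoic acid
Conditions: NaSMe (2.5 equiv), DMF, 0 °C → rt; aq. HCl
Reagents that add atoms: sodium methanethiolate [Na+].[S-]C
Why: SN2 displacement of a primary bromide by thiolate, in which the first equivalent of thiolate only deprotonates the acid and the resulting carboxylate is too weak a nucleophile to compete.

Step 7
Reactants: 9 4‑(3,4‑dimethoxy‑5‑methyl‑2‑oxo‑2H‑pyran‑6‑yl)butanoic acid (1.0 equiv); 11 8‑(methylsulfanyl)octanoic acid (3.0 equiv)
Product: 14 3,4‑dimethoxy‑5‑methyl‑6‑[10‑(methylsulfanyl)decyl]‑2H‑pyran‑2‑one, via pyranone‑butanoate NHPI ester 12 (not isolated), via 8‑(methylsulfanyl)octanoate NHPI ester 13 (not isolated)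
Conditions: NHPI (4.0 equiv), DIC (4.0 equiv), DMAP (cat.), CH2Cl2, rt, then solvent exchange to NMP; NiCl2·6H2O (20 mol%), 2,2':6',2''‑terpyridine (20 mol%), AgNO3 (0.3 equiv, Ag‑nanoparticle layer deposited on the cathode), Mg(+)/RVC(−), constant current, rt
Reagents that add atoms: N‑hydroxyphthalimide O=C1N(O)C(=O)c2ccccc12 (its atoms are carried only in intermediates 12 and 13 and are expelled again)
Why: Cathodically generated low‑valent Ni–terpyridine reduces each N‑acyloxyphthalimide by single‑electron transfer, the radical anions fragment with loss of CO2 and phthalimide anion to give the primary alkyl radicals at C3' of the pyranone side chain and at C7 of the 7‑(methylsulfanyl)heptyl unit, and the two are joined on nickel by radical capture and C(sp3)–C(sp3) reductive elimination. The closest known reaction type is the Ni‑electrocatalytic doubly decarboxylative coupling of two redox‑active esters formed in situ, a reductive relative of the mixed Kolbe electrolysis. No ring is closed and no stereocentre is formed. The step needs cross‑ over homo‑coupling, which is not intrinsic for two primary radicals and is secured statistically by the threefold excess of the cheap acid 11, both homodimers differing clearly in polarity from 14. It also needs chemoselectivity: the substrates are reduced at the cathode against a sacrificial Mg anode, so the thioether never meets an oxidising potential, and the electron‑rich 3,4‑dimethoxy‑2‑pyranone is reduced far less readily than the phthalimide esters.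

**Compound list**

1 | methyl 2‑methoxyacetate | COCC(=O)OC | starting material
2 | propanoyl chloride | CCC(=O)Cl | starting material
3 | methyl 2‑methoxy‑3‑oxopentanoate (racemic) | CCC(=O)C(OC)C(=O)OC | intermediate
4 | 5‑(tert‑butoxy)‑5‑oxopentanoic acid | CC(C)(C)OC(=O)CCCC(=O)O | starting material
5 | tert‑butyl 5‑(1H‑imidazol‑1‑yl)‑5‑oxopentanoate | CC(C)(C)OC(=O)CCCC(=O)n1ccnc1 | intermediate
6 | 9‑tert‑butyl 1‑methyl 2‑methoxy‑4‑methyl‑3,5‑dioxononanedioate (stereoisomer mixture) | CC(C)(C)OC(=O)CCCC(=O)C(C)C(=O)C(OC)C(=O)OC | intermediate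
7 | tert‑butyl 4‑(4‑hydroxy‑3‑methoxy‑5‑methyl‑2‑oxo‑2H‑pyran‑6‑yl)butanoate | CC(C)(C)OC(=O)CCCc1oc(=O)c(OC)c(O)c1C | intermediate
8 | tert‑butyl 4‑(3,4‑dimethoxy‑5‑methyl‑2‑oxo‑2H‑pyran‑6‑yl)butanoate | CC(C)(C)OC(=O)CCCc1oc(=O)c(OC)c(OC)c1C | intermediate
9 | 4‑(3,4‑dimethoxy‑5‑methyl‑2‑oxo‑2H‑pyran‑6‑yl)butanoic acid | OC(=O)CCCc1oc(=O)c(OC)c(OC)c1C | intermediate
10 | 8‑bromooctanoic acid | OC(=O)CCCCCCCBr | starting material
11 | 8‑(methylsulfanyl)octanoic acid | CSCCCCCCCC(=O)O | intermediate
12 | 1,3‑dioxoisoindolin‑2‑yl 4‑(3,4‑dimethoxy‑5‑methyl‑2‑oxo‑2H‑pyran‑6‑yl)butanoate | O=C(CCCc1oc(=O)c(OC)c(OC)c1C)ON1C(=O)c2ccccc2C1=O | intermediate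
13 | 1,3‑dioxoisoindolin‑2‑yl 8‑(methylsulfanyl)octanoate | CSCCCCCCCC(=O)ON1C(=O)c2ccccc2C1=O | intermediate
14 | 3,4‑dimethoxy‑5‑methyl‑6‑[10‑(methylsulfanyl)decyl]‑2H‑pyran‑2‑one | COc1c(C)c(CCCCCCCCCCSC)oc(=O)c1OC | target

**Step count and risks**

Total step count: 7. Longest linear sequence: 6 steps (1 → 2 → 3 → 4 → 5 → 7).

Steps most likely to fail:

1. Step 7 (key step). The thioether may bind to the silver‑coated cathode or to nickel and stall turnover, or statistical homocoupling may consume the pyranone partner. The fallback replaces the reductive electrochemical union by a decarboxylative Negishi‑type alkyl–alkyl coupling. It sets out from 9, which is converted with NHPI and DIC (CH2Cl2, rt) into the redox‑active ester 12, now isolated. In parallel, commercial 1,7‑dibromoheptane (BrCCCCCCCBr, used in excess) is mono‑substituted with NaSMe to give 1‑bromo‑7‑(methylsulfanyl)heptane F1. Magnesium in THF converts this into [7‑(methylsulfanyl)heptyl]magnesium bromide F2, and ZnCl2 (0.5 equiv) transmetalates it to bis[7‑(methylsulfanyl)heptyl]zinc F3. Nickel‑catalysed coupling of 12 with F3 (NiCl2·glyme, 2,2'‑bipyridine, THF/DMF, rt) should give 14 directly, where the fallback comes back to the route.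

2. Step 2. Proton transfer from the acidic diketo ester and from free imidazole may quench the dianion, or O‑acylation may compete, so that conversion stays low. The fallback replaces the Claisen acylation by an aldol addition followed by oxidation. It sets out from 3, whose dianion (LDA, 2 equiv, THF, −78 °C) is added to commercial tert‑butyl 5‑oxopentanoate (O=CCCCC(=O)OC(C)(C)C), an electrophile that leaves no product more acidic than the starting material. This should give 9‑tert‑butyl 1‑methyl 5‑hydroxy‑2‑methoxy‑4‑methyl‑3‑oxononanedioate F4. Dess–Martin oxidation of its secondary alcohol (CH2Cl2, NaHCO3, rt) should then give 6, where the fallback comes back to the route.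

3. Step 4. The ambident pyranone anion may be alkylated at the lactone carbonyl oxygen, giving the isomeric 2‑methoxy‑4‑pyranone beside or instead of the 2‑pyranone. The fallback replaces alkylation of the potassium salt by a redox‑condensation etherification of the un‑ionised hydroxypyranone. It sets out from 7, which is treated with methanol, PPh3 and DIAD (THF, 0 °C → rt; Mitsunobu reaction), conditions under which 4‑hydroxy‑2‑pyranones serve as the acidic partner and are etherified at O‑4. It comes back to the route at 8; no new compound is made (F0).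

**Further compounds**

F1 | step 7 | 1‑bromo‑7‑(methylsulfanyl)heptane | CSCCCCCCCBr
F2 | step 7 | [7‑(methylsulfanyl)heptyl]magnesium bromide | CSCCCCCCC[Mg]Br
F3 | step 7 | bis[7‑(methylsulfanyl)heptyl]zinc | CSCCCCCCC[Zn]CCCCCCCSC
F4 | step 2 | 9‑tert‑butyl 1‑methyl 5‑hydroxy‑2‑methoxy‑4‑methyl‑3‑oxononanedioate | COC(=O)C(OC)C(=O)C(C)C(O)CCCC(=O)OC(C)(C)C
F0 | step 4 | none | none
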